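**Plan**

1. Numbering (jatrophane): the cyclopentenone is C15–C1–C2–C3–C4 (C3 ketone, C15 acetoxy carbon), the 12-membered ring is C4–C15 (C14 ketone), and the oxolane oxygen links C6 and C9.
2. Retrosynthesis: remove the C15 acetate and return C14 to a silyloxy carbinol; cut C4–C15 (transannular aldol with loss of a C5 oxygen) to a 15-membered (Z)-3,15-enedione, which is a 3-methylfuran whose oxygen bridges C3 and C15. Then cut C11–C12 (ring-closing metathesis), C13–C14 (crotylboration), C3–C4 (furyllithium plus epoxide), C6–O (epoxide opening) and C9–C10 (prenylboration).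
3. Forward order: geranyl acetate gives the oxolane epoxide; 3-methylfuran is attached at C4; C14 and C13 are added; metathesis closes the furanophane; the furan is then unmasked so that the five-membered ring closes across the macrocycle; C14 is oxidised and C15 acetylated last.
4. Enabling feature: C3 and C15 are 1,4-related oxygenated carbons held cis by C1=C2 (bearing the C2 methyl), the retron of a 2,5-disubstituted 3-methylfuran. The furan is a temporary C3–O–C15 ring that fixes the Z-enedione and is cleaved in the key step; the C5 silyloxy group and the C14 stereocentre are helpers removed afterwards.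
5. Stereochemistry: C9 from reagent-controlled prenylboration; C6 (and helper C5) from Sharpless epoxidation plus invertive 5-exo cyclisation; C13 and helper C14 from catalytic anti-crotylboration; C15 from 1,2-induction by C14 in the transannular aldol; C4=C5 geometry from the ring-constrained E1cB.

Key step: step 13

Remark: TBS is tert-butyldimethylsilyl and (R)-TRIP is (R)-3,3'-bis(2,4,6-triisopropylphenyl)-1,1'-binaphthyl-2,2'-diyl hydrogen phosphate. The 11E geometry written for 18 and the C4 configuration written for 22 are assumptions without consequence, because both elements are erased in the following operation. The facial senses quoted for the two boron reagents (steps 2 and 9) are assigned from the usual behaviour of these reagent classes and would be confirmed on the first adducts.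

**Route**

Step 1
Reactants: 1 geranyl acetate
Product: 2 (2E)-3-methyl-6-oxohex-2-en-1-yl acetate
Conditions: O3 (1 equiv), CH2Cl2, pyridine, −78 °C; then Me2S, −78 → 23 °C
Reagents that add atoms: ozone, [O-][O+]=O
Why: Ozonolysis with reductive work-up should cleave only the electron-rich 6,7-alkene, because the 2,3-alkene is deactivated by the allylic acetate; no stereocentre is formed.

Step 2
Reactants: 2 (2E)-3-methyl-6-oxohex-2-en-1-yl acetate
Product: 4 (2E,6S)-3,7,7-trimethylnona-2,8-diene-1,6-diol, via hydroxy acetate 3 (not isolated)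
Conditions: Ipc2BH [from (−)-α-pinene], 3-methylbuta-1,2-diene, THF, −25 → 0 °C; then 2, Et2O, −78 °C; then NaOH, H2O2, 23 °C
Reagents that add atoms: B-(3-methylbut-2-en-1-yl)diisopinocampheylborane, C[C@@H]1[C@@H](B(CC=C(C)C)[C@H]2C[C@H]3C[C@@H]([C@@H]2C)C3(C)C)C[C@H]2C[C@@H]1C2(C)C, made in the flask from 3-methylbuta-1,2-diene, CC(C)=C=C
Why: In this Brown prenylboration the γ-carbon of the allylborane should add through a chair transition state to the Re face of the aldehyde, forming C9–C10, the quaternary C10 and the 9S carbinol under reagent control, while the alkaline peroxide work-up also removes the acetate.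

Step 3
Reactants: 4 (2E,6S)-3,7,7-trimethylnona-2,8-diene-1,6-diol
Product: 6 (1R)-1-[(2S,5S)-2-methyl-5-(2-methylbut-3-en-2-yl)oxolan-2-yl]ethane-1,2-diol, via epoxy alcohol 5 (not isolated)
Conditions: Ti(OiPr)4 (10 mol %), D-(−)-diethyl tartrate (12 mol %), t-BuOOH, 4 Å MS, CH2Cl2, −20 °C; then CSA (10 mol %), 0 °C
Reagents that add atoms: tert-butyl hydroperoxide, CC(C)(C)OO
Why: Sharpless asymmetric epoxidation of the E-allylic alcohol with the D-tartrate should give the (5R,6R)-epoxide (the homoallylic C9 alcohol and the vinyl group are inert), and acid-promoted 5-exo opening by the C9 hydroxyl at tertiary C6 with inversion then sets 6S in the 2,5-trans oxolane and leaves a 5R hydroxyl.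

Step 4
Reactants: 6 (1R)-1-[(2S,5S)-2-methyl-5-(2-methylbut-3-en-2-yl)oxolan-2-yl]ethane-1,2-diol
Product: 8 (2S,5S)-2-methyl-5-(2-methylbut-3-en-2-yl)-2-[(2R)-oxiran-2-yl]oxolane, via monotosylate 7 (not isolated)
Conditions: NaH (2.2 equiv), N-tosylimidazole (1.05 equiv), THF, 0 → 23 °C
Reagents that add atoms: none
Why: Selective sulfonylation of the primary hydroxyl followed by intramolecular Williamson displacement by the C5 alkoxide (one-pot diol-to-epoxide conversion) should keep the C5 configuration, because only the C4–O bond is broken.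

Step 5
Reactants: 9 3-methylfuran
Product: 10 2-bromo-3-methylfuran
Conditions: NBS, DMF, 0 → 23 °C; distilled and used at once
Reagents that add atoms: N-bromosuccinimide, O=C1CCC(=O)N1Br
Why: Electrophilic bromination of the furan should occur at the α-position next to the methyl group, which is activated by both the ring oxygen and the alkyl substituent.

Step 6
Reactants: 10 2-bromo-3-methylfuran; 8 (2S,5S)-2-methyl-5-(2-methylbut-3-en-2-yl)-2-[(2R)-oxiran-2-yl]oxolane
Product: 12 (1R)-2-(3-methylfuran-2-yl)-1-[(2S,5S)-2-methyl-5-(2-methylbut-3-en-2-yl)oxolan-2-yl]ethan-1-ol, via furyllithium 11 (not isolated)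
Conditions: t-BuLi (2.0 equiv), Et2O, −78 °C; then 8, THF, −78 → 23 °C
Reagents that add atoms: none
Why: Bromine–lithium exchange gives the 2-furyllithium regiospecifically, and SN2 opening of the monosubstituted epoxide at its terminal carbon should form the C3–C4 bond and release the C5 hydroxyl with C5 untouched.

Step 7
Reactants: 12 (1R)-2-(3-methylfuran-2-yl)-1-[(2S,5S)-2-methyl-5-(2-methylbut-3-en-2-yl)oxolan-2-yl]ethan-1-ol
Product: 13 tert-butyl(dimethyl)[(1R)-2-(3-methylfuran-2-yl)-1-[(2S,5S)-2-methyl-5-(2-methylbut-3-en-2-yl)oxolan-2-yl]ethoxy]silane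
Conditions: TBSOTf, 2,6-lutidine, CH2Cl2, −78 → 0 °C
Reagents that add atoms: tert-butyldimethylsilyl trifluoromethanesulfonate, CC(C)(C)[Si](C)(C)OS(=O)(=O)C(F)(F)F
Why: Silylation of the hindered secondary alcohol with the silyl triflate protects C5–O for the organolithium steps and installs the group that later leaves from C5.

Step 8
Reactants: 13 tert-butyl(dimethyl)[(1R)-2-(3-methylfuran-2-yl)-1-[(2S,5S)-2-methyl-5-(2-methylbut-3-en-2-yl)oxolan-2-yl]ethoxy]silane
Product: 15 5-[(2R)-2-{[tert-butyl(dimethyl)silyl]oxy}-2-[(2S,5S)-2-methyl-5-(2-methylbut-3-en-2-yl)oxolan-2-yl]ethyl]-4-methylfuran-2-carbaldehyde, via lithiofuran 14 (not isolated)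
Conditions: n-BuLi (1.2 equiv), THF, −78 → 0 °C; then DMF, −78 → 23 °C
Reagents that add atoms: N,N-dimethylformamide, CN(C)C=O
Why: α-Lithiation of the 2,3-dialkylfuran can only occur at the one remaining α-hydrogen (C15), and formylation of the lithiofuran with DMF installs C14.

Step 9
Reactants: 15 5-[(2R)-2-{[tert-butyl(dimethyl)silyl]oxy}-2-[(2S,5S)-2-methyl-5-(2-methylbut-3-en-2-yl)oxolan-2-yl]ethyl]-4-methylfuran-2-carbaldehyde
Product: 16 (1R,2R)-1-{5-[(2R)-2-{[tert-butyl(dimethyl)silyl]oxy}-2-[(2S,5S)-2-methyl-5-(2-methylbut-3-en-2-yl)oxolan-2-yl]ethyl]-4-methylfuran-2-yl}-2-methylbut-3-en-1-ol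
Conditions: (E)-crotylboronic acid pinacol ester (1.5 equiv), (R)-TRIP (5 mol %), 4 Å MS, toluene, −30 °C
Reagents that add atoms: (E)-crotylboronic acid pinacol ester, C/C=C/CB1OC(C)(C)C(C)(C)O1
Why: In this chiral phosphoric acid-catalysed crotylboration the E-boronate reacts through a closed chair transition state (anti adduct) on the Re face selected by the catalyst, which should set 13R (kept) and 14R (helper).

Step 10
Reactants: 16 (1R,2R)-1-{5-[(2R)-2-{[tert-butyl(dimethyl)silyl]oxy}-2-[(2S,5S)-2-methyl-5-(2-methylbut-3-en-2-yl)oxolan-2-yl]ethyl]-4-methylfuran-2-yl}-2-methylbut-3-en-1-ol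
Product: 17 bis-TBS ether of 16 (14-O-TBS, 5-O-TBS diene)
Conditions: TBSOTf, 2,6-lutidine, CH2Cl2, −78 → 0 °C
Reagents that add atoms: tert-butyldimethylsilyl trifluoromethanesulfonate, CC(C)(C)[Si](C)(C)OS(=O)(=O)C(F)(F)F
Why: Silylation prevents the free furfuryl alcohol from trapping the later enedione as a pyranone hemiketal and supplies the non-chelating polar group that directs the aldol.

Step 11
Reactants: 17 bis-TBS ether of 16
Product: 18 (5R,6S,9S,11E,13R,14R)-5,14-bis(tert-butyldimethylsilyloxy)-3,15:6,9-diepoxy-4,15-secojatropha-1(15),2,11-triene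
Conditions: second-generation Grubbs catalyst (15 mol %), toluene (1 mM), 80 °C
Reagents that add atoms: none
Why: Ring-closing metathesis should load at the less hindered C13 vinyl group and close onto the neopentyl vinyl group with loss of ethene, giving the 15-membered carbocycle C1–C15 bridged by the furan oxygen (C3–O–C15) and the oxolane oxygen.

Step 12
Reactants: 18 (5R,6S,9S,11E,13R,14R)-5,14-bis(tert-butyldimethylsilyloxy)-3,15:6,9-diepoxy-4,15-secojatropha-1(15),2,11-triene
Product: 19 (5R,6S,9S,13R,14R)-5,14-bis(tert-butyldimethylsilyloxy)-3,15:6,9-diepoxy-4,15-secojatropha-1(15),2-diene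
Conditions: H2 (1 atm), [Ir(cod)(PCy3)(py)]PF6 (10 mol %), CH2Cl2, 23 °C
Reagents that add atoms: none
Why: Homogeneous hydrogenation with this cationic iridium catalyst should reduce the hindered disubstituted C11=C12 alkene while the aromatic furan and the silyl ethers are untouched; no stereocentre is formed.

Step 13
Reactants: 19 (5R,6S,9S,13R,14R)-5,14-bis(tert-butyldimethylsilyloxy)-3,15:6,9-diepoxy-4,15-secojatropha-1(15),2-diene
Product: 23 (4E,6S,9S,13R,14R,15S)-14-(tert-butyldimethylsilyloxy)-6,9-epoxy-15-hydroxyjatropha-1,4-dien-3-one, via endoperoxide 20 (not isolated), via enedione 21 (not isolated), via aldol adduct 22 (not isolated)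
Conditions: O2, visible light, methylene blue (cat.), CH2Cl2, −78 °C; then Me2S, −78 → 0 °C; then DBU (2 equiv), 0 → 40 °C
Reagents that add atoms: dioxygen (as singlet oxygen), O=O
Why: Singlet oxygen adds [4+2] across furan carbons C3 and C15, Me2S reduces the endoperoxide to the (Z)-C1=C2 3,15-enedione, DBU enolises the C4 methylene of the C3 ketone, the enolate adds to the C15 ketone across the ring, and E1cB loss of silanolate from C5 gives the exocyclic C4=C5 enone. The closest known reaction type is the oxidative opening of 2,5-dialkylfurans to cis-enediones followed by base-mediated intramolecular, including transannular, aldol closure to 4-hydroxycyclopent-2-enones. The five-membered ring C15–C1–C2–C3–C4 closes in the 5-(enolendo)-exo-trig mode, formally disfavoured but routine for cis-ene-1,4-diones, and the same bond divides the 15-membered carbocycle so that the 12-membered ring C4–C15 arises without a separate closure. C15 is set by the 14R silyloxy group (polar Felkin–Anh: the C14–O bond anti to the incoming C4, with the ring tether through C13 on the attacking Si face), which should give 15S; the transient C4 centre is erased, and the E geometry of C4=C5 follows from the ring (C6 cis to C15) and thermodynamic control. The step needs C4 rather than C14 enolisation (a methylene against a hindered silyloxy methine, and only the C4 pathway is drained irreversibly by the elimination), ring closure before silanolate loss (a poor leaving group against a fast five-ring aldol), and retention of the Z-enedione, which is fixed at birth by the furan and consumed cold.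

Step 14
Reactants: 23 (4E,6S,9S,13R,14R,15S)-14-(tert-butyldimethylsilyloxy)-6,9-epoxy-15-hydroxyjatropha-1,4-dien-3-one
Product: 24 (4E,6S,9S,13R,14R,15S)-6,9-epoxy-14,15-dihydroxyjatropha-1,4-dien-3-one
Conditions: HF·pyridine, pyridine, THF, 0 → 23 °C
Reagents that add atoms: none
Why: Fluoride cleavage of the remaining silyl ether under mildly acidic conditions should be tolerated by the cross-conjugated dienone and the tertiary alcohol, which cannot undergo retro-aldol because C4 is sp2.

Step 15
Reactants: 24 (4E,6S,9S,13R,14R,15S)-6,9-epoxy-14,15-dihydroxyjatropha-1,4-dien-3-one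
Product: 25 (4E,6S,9S,13R,15S)-6,9-epoxy-15-hydroxyjatropha-1,4-diene-3,14-dione
Conditions: Dess–Martin periodinane, pyridine, CH2Cl2, 0 → 23 °C
Reagents that add atoms: none
Why: Dess–Martin oxidation converts only the secondary C14 alcohol (the tertiary C15 alcohol cannot be oxidised), removing the helper stereocentre under buffered conditions that should not epimerise C13.

Step 16
Reactants: 25 (4E,6S,9S,13R,15S)-6,9-epoxy-15-hydroxyjatropha-1,4-diene-3,14-dione
Product: 26 (4E,6S,9S,13R,15S)-15-acetoxy-6,9-epoxyjatropha-1,4-diene-3,14-dione (CNP0144863.1)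
Conditions: Ac2O, DMAP, Et3N, CH2Cl2, 23 → 40 °C
Reagents that add atoms: acetic anhydride, CC(=O)OC(C)=O
Why: DMAP-catalysed (Steglich-type) acylation of the tertiary α-hydroxy ketone should give the acetate without breaking any bond to C15 or C13.

**Compound list**

1 | geranyl acetate, (2E)-3,7-dimethylocta-2,6-dien-1-yl acetate | CC(C)=CCC/C(C)=C/COC(C)=O | starting material
2 | (2E)-3-methyl-6-oxohex-2-en-1-yl acetate | O=CCC/C(C)=C/COC(C)=O | intermediate
3 | (2E,6S)-6-hydroxy-3,7,7-trimethylnona-2,8-dien-1-yl acetate | CC(=O)OC/C=C(C)/CC[C@H](O)C(C)(C)C=C | intermediate (not isolated)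
4 | (2E,6S)-3,7,7-trimethylnona-2,8-diene-1,6-diol | OC/C=C(C)/CC[C@H](O)C(C)(C)C=C | intermediate
5 | [(2R,3R)-3-[(3S)-3-hydroxy-4,4-dimethylhex-5-en-1-yl]-3-methyloxiran-2-yl]methanol | OC[C@H]1O[C@]1(C)CC[C@H](O)C(C)(C)C=C | intermediate (not isolated)
6 | (1R)-1-[(2S,5S)-2-methyl-5-(2-methylbut-3-en-2-yl)oxolan-2-yl]ethane-1,2-diol | OC[C@@H](O)[C@]1(C)CC[C@H](O1)C(C)(C)C=C | intermediate
7 | (2R)-2-hydroxy-2-[(2S,5S)-2-methyl-5-(2-methylbut-3-en-2-yl)oxolan-2-yl]ethyl 4-methylbenzenesulfonate | Cc1ccc(cc1)S(=O)(=O)OC[C@@H](O)[C@]1(C)CC[C@H](O1)C(C)(C)C=C | intermediate (not isolated)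
8 | (2S,5S)-2-methyl-5-(2-methylbut-3-en-2-yl)-2-[(2R)-oxiran-2-yl]oxolane | C1O[C@H]1[C@]2(C)CC[C@H](O2)C(C)(C)C=C | intermediate
9 | 3-methylfuran | Cc1ccoc1 | starting material
10 | 2-bromo-3-methylfuran | Cc1ccoc1Br | intermediate
11 | (3-methylfuran-2-yl)lithium | Cc1ccoc1[Li] | intermediate (not isolated)
12 | (1R)-2-(3-methylfuran-2-yl)-1-[(2S,5S)-2-methyl-5-(2-methylbut-3-en-2-yl)oxolan-2-yl]ethan-1-ol | Cc1ccoc1C[C@@H](O)[C@]1(C)CC[C@H](O1)C(C)(C)C=C | intermediate
13 | tert-butyl(dimethyl)[(1R)-2-(3-methylfuran-2-yl)-1-[(2S,5S)-2-methyl-5-(2-methylbut-3-en-2-yl)oxolan-2-yl]ethoxy]silane | Cc1ccoc1C[C@@H](O[Si](C)(C)C(C)(C)C)[C@]1(C)CC[C@H](O1)C(C)(C)C=C | intermediate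
14 | 5-lithio derivative of 13 (lithium at the free furan α-carbon, C15) | [Li]c1cc(C)c(o1)C[C@@H](O[Si](C)(C)C(C)(C)C)[C@]1(C)CC[C@H](O1)C(C)(C)C=C | intermediate (not isolated)
15 | 5-[(2R)-2-{[tert-butyl(dimethyl)silyl]oxy}-2-[(2S,5S)-2-methyl-5-(2-methylbut-3-en-2-yl)oxolan-2-yl]ethyl]-4-methylfuran-2-carbaldehyde | O=Cc1cc(C)c(o1)C[C@@H](O[Si](C)(C)C(C)(C)C)[C@]1(C)CC[C@H](O1)C(C)(C)C=C | intermediate
16 | (1R,2R)-1-{5-[(2R)-2-{[tert-butyl(dimethyl)silyl]oxy}-2-[(2S,5S)-2-methyl-5-(2-methylbut-3-en-2-yl)oxolan-2-yl]ethyl]-4-methylfuran-2-yl}-2-methylbut-3-en-1-ol | C=C[C@@H](C)[C@@H](O)c1cc(C)c(o1)C[C@@H](O[Si](C)(C)C(C)(C)C)[C@]1(C)CC[C@H](O1)C(C)(C)C=C | intermediate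
17 | bis-TBS ether of 16 (TBS on the C14 and C5 oxygens; 13R,14R,5R,6S,9S) | C=C[C@@H](C)[C@@H](O[Si](C)(C)C(C)(C)C)c1cc(C)c(o1)C[C@@H](O[Si](C)(C)C(C)(C)C)[C@]1(C)CC[C@H](O1)C(C)(C)C=C | intermediate
18 | (5R,6S,9S,11E,13R,14R)-5,14-bis(tert-butyldimethylsilyloxy)-3,15:6,9-diepoxy-4,15-secojatropha-1(15),2,11-triene (furanophane alkene) | c12cc(C)c(o1)C[C@@H](O[Si](C)(C)C(C)(C)C)[C@]1(C)CC[C@H](O1)C(C)(C)/C=C/[C@@H](C)[C@H]2O[Si](C)(C)C(C)(C)C | intermediate
19 | (5R,6S,9S,13R,14R)-5,14-bis(tert-butyldimethylsilyloxy)-3,15:6,9-diepoxy-4,15-secojatropha-1(15),2-diene (furanophane) | c12cc(C)c(o1)C[C@@H](O[Si](C)(C)C(C)(C)C)[C@]1(C)CC[C@H](O1)C(C)(C)CC[C@@H](C)[C@H]2O[Si](C)(C)C(C)(C)C | intermediate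
20 | furan 2,5-endoperoxide of 19 (3,15-epidioxy-3,15-epoxide; C3 and C15 bridgehead configuration not defined, either face converges) | C123C=C(C)C(O1)(OO2)C[C@@H](O[Si](C)(C)C(C)(C)C)[C@]1(C)CC[C@H](O1)C(C)(C)CC[C@@H](C)[C@H]3O[Si](C)(C)C(C)(C)C | intermediate (not isolated)
21 | (1Z,5R,6S,9S,13R,14R)-5,14-bis(tert-butyldimethylsilyloxy)-6,9-epoxy-4,15-secojatroph-1-ene-3,15-dione | O=C1/C=C(C)\C(=O)C[C@@H](O[Si](C)(C)C(C)(C)C)[C@]2(C)CC[C@H](O2)C(C)(C)CC[C@@H](C)[C@H]1O[Si](C)(C)C(C)(C)C | intermediate (not isolated)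
22 | (4R,5R,6S,9S,13R,14R,15S)-5,14-bis(tert-butyldimethylsilyloxy)-6,9-epoxy-15-hydroxyjatroph-1-en-3-one | O[C@@]12C=C(C)C(=O)[C@@H]1[C@@H](O[Si](C)(C)C(C)(C)C)[C@]1(C)CC[C@H](O1)C(C)(C)CC[C@@H](C)[C@H]2O[Si](C)(C)C(C)(C)C | intermediate (not isolated)
23 | (4E,6S,9S,13R,14R,15S)-14-(tert-butyldimethylsilyloxy)-6,9-epoxy-15-hydroxyjatropha-1,4-dien-3-one | O[C@@]12C=C(C)C(=O)/C1=C/[C@]1(C)CC[C@H](O1)C(C)(C)CC[C@@H](C)[C@H]2O[Si](C)(C)C(C)(C)C | intermediate
24 | (4E,6S,9S,13R,14R,15S)-6,9-epoxy-14,15-dihydroxyjatropha-1,4-dien-3-one | O[C@@]12C=C(C)C(=O)/C1=C/[C@]1(C)CC[C@H](O1)C(C)(C)CC[C@@H](C)[C@H]2O | intermediate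
25 | (4E,6S,9S,13R,15S)-6,9-epoxy-15-hydroxyjatropha-1,4-diene-3,14-dione | O[C@@]12C=C(C)C(=O)/C1=C/[C@]1(C)CC[C@H](O1)C(C)(C)CC[C@@H](C)C2=O | intermediate
26 | (4E,6S,9S,13R,15S)-15-acetoxy-6,9-epoxyjatropha-1,4-diene-3,14-dione (CNP0144863.1) | CC(=O)O[C@@]12C=C(C)C(=O)/C1=C/[C@]1(C)CC[C@H](O1)C(C)(C)CC[C@@H](C)C2=O | target

**Step count and risks**

Total steps: 16. Longest linear sequence: 15 (steps 1–4 and 6–16; step 5 is the side branch).

1. Step 13. What may go wrong: the C4 enolate may add to the wrong face of the C15 ketone if ring strain overrides the 1,2-induction from C14; enolisation toward C14 or silanolate loss before ring closure are lesser concerns.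

2. Step 11. What may go wrong: oligomerisation or no ring closure, because the neopentyl vinyl group engages slowly and the doubly bridged furanophane is strained. Fallback (five-membered ring first, macrocycle second; sets out from 17, returns at 22): the furan of 17 would be unmasked first with singlet oxygen and then Me2S, via the endoperoxide F1, to the open-chain (Z)-enedione F2. Et3N would cyclise this to the 4-hydroxycyclopentenone F3, with C15 set by the same Felkin–Anh control in an open chain. Ring-closing metathesis of F3 then has to close only the 12-membered carbocycle and would give the bicyclic alkene F4. Hydrogenation of its disubstituted alkene with H2 and RhCl(PPh3)3, the trisubstituted enone being left, would give 22, which DBU converts to 23.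

3. Step 16. What may go wrong: acyloin (α-ketol) shift of the tertiary α-hydroxy ketone, epimerisation at C13, or incomplete acylation of the crowded tertiary alcohol. Fallback (acetylation before C14 becomes a ketone; sets out from 23, returns at 26): 23 would be acetylated with Ac2O and DMAP to the acetate F5 while C14 is still a silyloxy-bearing sp3 carbon. HF·pyridine would release the alcohol F6, and Dess–Martin oxidation of F6 gives 26 directly.

**Further compounds**

F1 | step 11 | furan 2,5-endoperoxide of 17 (bridgehead configuration not defined) | C=C[C@@H](C)[C@@H](O[Si](C)(C)C(C)(C)C)C12C=C(C)C(O1)(OO2)C[C@@H](O[Si](C)(C)C(C)(C)C)[C@]1(C)CC[C@H](O1)C(C)(C)C=C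
F2 | step 11 | open-chain (Z)-3,15-enedione from 17 (both vinyl groups intact) | C=C[C@@H](C)[C@@H](O[Si](C)(C)C(C)(C)C)C(=O)/C=C(C)\C(=O)C[C@@H](O[Si](C)(C)C(C)(C)C)[C@]1(C)CC[C@H](O1)C(C)(C)C=C
F3 | step 11 | 4-hydroxycyclopent-2-enone from F2 (C4–C15 bond formed, 15S, both vinyl groups intact, ring between C11 and C12 open) | C=C[C@@H](C)[C@@H](O[Si](C)(C)C(C)(C)C)[C@]1(O)C=C(C)C(=O)[C@@H]1[C@@H](O[Si](C)(C)C(C)(C)C)[C@]2(C)CC[C@H](O2)C(C)(C)C=C
F4 | step 11 | 11,12-didehydro derivative of 22 (11E) | O[C@@]12C=C(C)C(=O)[C@@H]1[C@@H](O[Si](C)(C)C(C)(C)C)[C@]1(C)CC[C@H](O1)C(C)(C)/C=C/[C@@H](C)[C@H]2O[Si](C)(C)C(C)(C)C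
F5 | step 16 | (4E,6S,9S,13R,14R,15S)-15-acetoxy-14-(tert-butyldimethylsilyloxy)-6,9-epoxyjatropha-1,4-dien-3-one | CC(=O)O[C@@]12C=C(C)C(=O)/C1=C/[C@]1(C)CC[C@H](O1)C(C)(C)CC[C@@H](C)[C@H]2O[Si](C)(C)C(C)(C)C
F6 | step 16 | (4E,6S,9S,13R,14R,15S)-15-acetoxy-6,9-epoxy-14-hydroxyjatropha-1,4-dien-3-one | CC(=O)O[C@@]12C=C(C)C(=O)/C1=C/[C@]1(C)CC[C@H](O1)C(C)(C)CC[C@@H](C)[C@H]2O
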